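**Assumption:** the target has no stereocentre and no stereogenic double bond, so "single enantiomer" simply means the compound as drawn (1H-pyrrole tautomer).

**Retrosynthetic overview**
- The only ring, the pyrrole, is formed last and in one step: cutting C2–C3 and C4–C5 gives henicos-1-yne and methyl isocyanoacetate (formal [3+2]).
- Polarity logic of that step: the glycine carbon is used as an α-isocyano carbanion (N–C d1 instead of a1), and the carbene-like isocyanide carbon inserts into the metallated alkyne. This makes the alkyl-bearing alkyne carbon an acceptor, so two carbons that are both nucleophilic in the free partners (C2 and C3) are joined.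
- Henicos-1-yne comes from 1-bromononadecane and acetylide (C19 + C2).
- No stereocentres and no protecting groups; the free N–H and the methyl ester come directly from the isocyanoacetate.

**Route**

Step 1
Reactants: 1 1-bromononadecane; 2 lithium acetylide–ethylenediamine complex
Product: 3 henicos-1-yne
Conditions: 2 (1.5 equiv), DMSO/THF (3:1), 10 °C → rt, 6 h; aq. NH4Cl
Reagents that add atoms: none
Why: SN2 alkylation of a terminal acetylide by an unbranched primary bromide in a dipolar aprotic medium (THF keeps the waxy C19 bromide in solution), for which E2 is only a minor pathway; no stereocentre is formed.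

Step 2
Reactants: 3 henicos-1-yne; 4 methyl isocyanoacetate
Product: 6 methyl 3-nonadecyl-1H-pyrrole-2-carboxylate, via methyl 3-nonadecyl-2H-pyrrole-2-carboxylate 5 (not isolated)
Conditions: Ag2CO3 (10 mol%), 4 (1.5 equiv), NMP, 80 °C, 3 h, N2
Reagents that add atoms: none
Why: Silver-catalysed isocyanide–alkyne formal [3+2] cycloaddition of an α-metallated isocyanide (Schöllkopf-type reagent): methyl isocyanoacetate is a polarity-reversed glycine unit whose N-bearing carbon (an a1 centre in imine chemistry) reacts as a d1 carbanion and whose carbene-like isocyanide carbon inserts 1,1 into the Ag–C bond of the argentated alkyne, turning the formerly nucleophilic alkyl-bearing alkyne carbon into the acceptor β-carbon of an ynimine, so that 5-endo-dig closure joins C2 and C3 (both nucleophilic in the free partners) and fixes the 2-ester/3-alkyl pattern with the isocyanide carbon as C5, after which protodemetalation gives 2H-pyrrole 5 that aromatises by H shift in an addition where every atom of 3 and 4 ends up in 6; the transient C2 stereocentre of 5 is racemic and is erased, and the product has no stereocentre.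

**Compound list**
1 | 1-bromononadecane | CCCCCCCCCCCCCCCCCCCBr | starting material
2 | lithium acetylide–ethylenediamine complex | [Li]C#C.NCCN | starting material
3 | henicos-1-yne | CCCCCCCCCCCCCCCCCCCC#C | intermediate
4 | methyl isocyanoacetate | [C-]#[N+]CC(=O)OC | starting material
5 | methyl 3-nonadecyl-2H-pyrrole-2-carboxylate (racemic; not isolated) | CCCCCCCCCCCCCCCCCCCC1=CC=NC1C(=O)OC | intermediate
6 | methyl 3-nonadecyl-1H-pyrrole-2-carboxylate | CCCCCCCCCCCCCCCCCCCc1cc[nH]c1C(=O)OC | target

**Totals**
Total step count: 2. Longest linear sequence: 2 steps (1 → 3 → 6).

**Steps most likely to fail** (the route has only two steps, so both are ranked, most risky first)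

1. Step 2. An unactivated long-chain alkyl alkyne is less reactive than the aryl alkynes that work best in this cycloaddition, and the isocyanoacetate can oligomerise or the alkyne homocouple before ring formation. The fallback sets out from 3 and comes back at 6, replacing the cycloaddition by condensation chemistry. Markovnikov hydration of 3 (Ph3PAuCl/AgOTf cat., aq. MeOH/dioxane, 60 °C) gives henicosan-2-one F1. Heating F1 with N,N-dimethylformamide dimethyl acetal (neat, 110 °C) condenses at the methyl group to give (E)-1-(dimethylamino)docos-1-en-3-one F2; some reaction at the methylene side is the risk here. Amine exchange with glycine methyl ester hydrochloride/Et3N in MeOH gives methyl N-[(Z)-3-oxodocos-1-en-1-yl]glycinate F3. NaOMe in MeOH at reflux then closes the ring (glycinate CH2 onto the ketone, loss of water) to give 6.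

2. Step 1. The waxy bromide may react sluggishly in DMSO, with E2 to nonadec-1-ene and some dialkylation as side reactions. The fallback sets out from 1 and comes back at 3, building the alkyne by two one-carbon additions instead of an SN2 reaction with a C2 nucleophile. Mg turnings in THF convert 1 into nonadecylmagnesium bromide F4. Formylation of F4 with DMF (0 °C, then aqueous work-up) gives icosanal F5. Ohira–Bestmann homologation of F5 (dimethyl (1-diazo-2-oxopropyl)phosphonate, K2CO3, MeOH/THF, rt) gives 3.

**Further compounds**
F1 | step 2 | henicosan-2-one | CCCCCCCCCCCCCCCCCCCC(C)=O
F2 | step 2 | (E)-1-(dimethylamino)docos-1-en-3-one | CCCCCCCCCCCCCCCCCCCC(=O)/C=C/N(C)C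
F3 | step 2 | methyl N-[(Z)-3-oxodocos-1-en-1-yl]glycinate | CCCCCCCCCCCCCCCCCCCC(=O)/C=C\NCC(=O)OC
F4 | step 1 | nonadecylmagnesium bromide | CCCCCCCCCCCCCCCCCCC[Mg]Br
F5 | step 1 | icosanal | CCCCCCCCCCCCCCCCCCCC=O
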